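**Target:** catechin-(4α→8)-catechin-(4α→8)-catechin-(4α→8)-epicatechin. Units are counted 1 (top) to 4 (bottom, epicatechin). The three upper units are 2R,3S with a 3,4-trans 4α-aryl bond; the bottom unit is 2R,3R.

**Retrosynthetic overview**
1. No ring is built: all C2/C3 stereocentres and all rings come from commercial (+)-catechin and (−)-epicatechin; only the three C4–C8 bonds and their C4 centres are made.
2. Last step: global hydrogenolysis of sixteen benzyl ethers and one C8 bromine cap.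
3. Central bond (C4 of unit 2 to C8 of unit 3): 2+2 union of a bromo-capped catechin–catechin dimer carrying a cis-3,4-diol with a catechin–epicatechin dimer, by a proposed arylboronic acid-catalysed dehydrative Friedel–Crafts reaction.
4. The diol comes from DDQ/water oxidation at the only CH2 of the capped dimer; both dimers come from 4-(2-ethoxyethoxy) monomer electrophiles and benzylated monomers.
5. Bond order: unit 1–unit 2 and unit 3–unit 4 bonds in parallel, central bond last.

Assumption: DDQ-mediated oxygenation at C4 of a 2,3-trans flavan is taken to give the 3,4-cis (4β-O) isomer; C4 is ionised again in the following coupling, so this choice does not affect the final stereochemistry.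

**Route**

Step 1
Reactants: 1 (+)-catechin
Product: 2 5,7,3',4'-tetra-O-benzyl-(+)-catechin
Conditions: BnBr (4.4 equiv), K2CO3 (5 equiv), DMF, 0 °C to rt
Reagents that add atoms: benzyl bromide, BrCc1ccccc1
Why: Only the four phenols are deprotonated by carbonate, so they are benzylated while the secondary 3-OH stays free (Williamson ether synthesis); no stereocentre is touched.

Step 2
Reactants: 3 (−)-epicatechin
Product: 4 5,7,3',4'-tetra-O-benzyl-(−)-epicatechin
Conditions: BnBr (4.4 equiv), K2CO3 (5 equiv), DMF, 0 °C to rt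
Reagents that add atoms: benzyl bromide, BrCc1ccccc1
Why: Same phenol-selective Williamson ether synthesis as step 1, run cold to avoid base-induced C2 epimerisation.

Step 3
Reactants: 2 tetra-O-benzylcatechin
Product: 5 (2R,3S,4S)-tetra-O-benzyl-4-(2-ethoxyethoxy)flavan-3-ol
Conditions: DDQ (2 equiv), 2-ethoxyethanol (5 equiv), CH2Cl2, rt
Reagents that add atoms: 2-ethoxyethanol, CCOCCO
Why: DDQ abstracts the benzylic C4 hydride (cation stabilised by the 5,7-dialkoxy ring A and O1) and the alcohol traps it cis to the 3-OH; this is an oxidative benzylic C–H alkoxylation.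

Step 4
Reactants: 5 4-(2-ethoxyethoxy) catechin electrophile; 4 tetra-O-benzylepicatechin (3 equiv, excess recovered)
Product: 6 octa-O-benzyl procyanidin B4 (tetra-O-benzylcatechin-(4α→8)-tetra-O-benzylepicatechin)
Conditions: Me3SiOTf (0.2 equiv), CH2Cl2, −78 °C
Reagents that add atoms: none
Why: The Lewis acid ionises the C4 ether and C8 of 4 (the most nucleophilic, least hindered ring A position) attacks anti to the 3-OH, setting C4 as 3,4-trans (4α, S) in a Friedel–Crafts alkylation; excess 4 suppresses chain growth.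

Step 5
Reactants: 2 tetra-O-benzylcatechin
Product: 7 8-bromo-5,7,3',4'-tetra-O-benzyl-(+)-catechin
Conditions: NBS (1.0 equiv), CH2Cl2, −78 °C to rt
Reagents that add atoms: N-bromosuccinimide, O=C1CCC(=O)N1Br
Why: Electrophilic aromatic bromination goes selectively to C8, the most electron-rich and accessible position of ring A, giving a cap that blocks later self-condensation.

Step 6
Reactants: 7 8-bromo-tetra-O-benzylcatechin
Product: 8 (2R,3S,4S)-8-bromo-tetra-O-benzyl-4-(2-ethoxyethoxy)flavan-3-ol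
Conditions: DDQ (2.5 equiv), 2-ethoxyethanol (5 equiv), CH2Cl2, rt
Reagents that add atoms: 2-ethoxyethanol, CCOCCO
Why: Same oxidative benzylic C–H alkoxylation as step 3; the aryl bromide is inert to DDQ.

Step 7
Reactants: 8 bromo-capped 4-(2-ethoxyethoxy) electrophile; 2 tetra-O-benzylcatechin (2 equiv)
Product: 9 8-bromo-octa-O-benzyl procyanidin B3 ([8-bromo-tetra-O-benzylcatechin]-(4α→8)-[tetra-O-benzylcatechin])
Conditions: Me3SiOTf (0.2 equiv), CH2Cl2, −78 °C
Reagents that add atoms: none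
Why: Friedel–Crafts alkylation as in step 4, with C8 of 2 attacking the C4 cation anti to the 3-OH (4α, 3,4-trans); the bromine cap leaves the product with no reactive C8 on its top unit.

Step 8
Reactants: 9 bromo-capped catechin–catechin dimer
Product: 10 bromo-capped dimer with a 4β-hydroxyl on the lower unit (lower unit is a (2R,3S,4S)-3,4-cis-diol)
Conditions: DDQ (1.5 equiv), CH2Cl2/H2O 18:1, rt
Reagents that add atoms: water, O
Why: DDQ abstracts hydride from the only benzylic CH2 (C4 of the lower unit; the interflavan C4–H is a hindered diarylmethine that cannot align with ring A) and water traps the cation cis to the 3-OH, an oxidative benzylic C–H hydroxylation.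

Step 9
Reactants: 10 bromo-capped dimer cis-3,4-diol; 6 octa-O-benzyl procyanidin B4 (1.1 equiv)
Product: 12 bromo-capped hexadeca-O-benzyl tetramer, via dioxaborolane 11 (not isolated)
Conditions: pentafluorophenylboronic acid C6F5B(OH)2 (10 mol%), CH2Cl2/(CF3)2CHOH 4:1, 4 Å MS, −20 °C to rt
Reagents that add atoms: none
Why: Proposed new method: the electron-poor boronic acid condenses reversibly with the only cis-1,2-diol present (O3/O4 of the lower unit of 10) to give dioxaborolane 11; its benzylic C4–O bond ionises because ArB(OR)O− is a far better leaving group than hydroxide and the fluoro alcohol hydrogen-bonds to it, giving a ring A/O1-stabilised C4 cation whose β-face is shielded by the boron still tethered to O3; C8 of the top unit of 6 then attacks the α-face, setting the new C4 centre 3,4-trans (4α→8), and proton transfer to the boronate oxygen plus ester exchange with the next diol turns the catalyst over with water as the only by-product, while the bromine cap prevents 10 or 12 from chain-extending; the closest known reaction types are arylboronic acid-catalysed dehydrative Friedel–Crafts benzylation with benzylic alcohols and boronic/borinic acid activation of cis-diols, neither shown on flavan-3,4-diols or for interflavan bond formation.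

Step 10
Reactants: 12 bromo-capped hexadeca-O-benzyl tetramer
Product: 13 catechin-(4α→8)-catechin-(4α→8)-catechin-(4α→8)-epicatechin (target)
Conditions: H2 (1 atm), Pd(OH)2/C (20 wt%), Et3N (1.5 equiv), THF/MeOH/H2O 20:20:1, rt; Sephadex LH-20
Reagents that add atoms: none
Why: Catalytic hydrogenolysis cleaves all sixteen benzyl ethers and the aryl C–Br bond in one operation, with Et3N buffering the HBr so the acid-labile interflavan bonds and all stereocentres are untouched.

**Compound list**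
1 | (+)-catechin, (2R,3S)-2-(3,4-dihydroxyphenyl)chromane-3,5,7-triol | Oc1cc(O)c2c(c1)O[C@H](c1ccc(O)c(O)c1)[C@@H](O)C2 | starting material
2 | 5,7,3',4'-tetra-O-benzyl-(+)-catechin (2R,3S; 3-OH free) | c1ccccc1COc1cc(OCc2ccccc2)c2c(c1)O[C@H](c1ccc(OCc3ccccc3)c(OCc3ccccc3)c1)[C@@H](O)C2 | intermediate
3 | (−)-epicatechin, (2R,3R)-2-(3,4-dihydroxyphenyl)chromane-3,5,7-triol | Oc1cc(O)c2c(c1)O[C@H](c1ccc(O)c(O)c1)[C@H](O)C2 | starting material
4 | 5,7,3',4'-tetra-O-benzyl-(−)-epicatechin (2R,3R; 3-OH free) | c1ccccc1COc1cc(OCc2ccccc2)c2c(c1)O[C@H](c1ccc(OCc3ccccc3)c(OCc3ccccc3)c1)[C@H](O)C2 | intermediate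
5 | (2R,3S,4S)-5,7,3',4'-tetra-O-benzyl-4-(2-ethoxyethoxy)flavan-3-ol (4β-O, 3,4-cis) | c1ccccc1COc1cc(OCc2ccccc2)c2c(c1)O[C@H](c1ccc(OCc3ccccc3)c(OCc3ccccc3)c1)[C@@H](O)[C@H]2OCCOCC | intermediate
6 | octa-O-benzyl procyanidin B4: tetra-O-benzylcatechin-(4α→8)-tetra-O-benzylepicatechin; upper unit 2R,3S,4S, lower unit 2R,3R | c1ccccc1COc1cc(OCc2ccccc2)c2c(c1)O[C@H](c1ccc(OCc3ccccc3)c(OCc3ccccc3)c1)[C@@H](O)[C@@H]2c1c(OCc3ccccc3)cc(OCc3ccccc3)c2c1O[C@H](c1ccc(OCc3ccccc3)c(OCc3ccccc3)c1)[C@H](O)C2 | intermediate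
7 | 8-bromo-5,7,3',4'-tetra-O-benzyl-(+)-catechin | c1ccccc1COc1cc(OCc2ccccc2)c2c(c1Br)O[C@H](c1ccc(OCc3ccccc3)c(OCc3ccccc3)c1)[C@@H](O)C2 | intermediate
8 | (2R,3S,4S)-8-bromo-5,7,3',4'-tetra-O-benzyl-4-(2-ethoxyethoxy)flavan-3-ol | c1ccccc1COc1cc(OCc2ccccc2)c2c(c1Br)O[C@H](c1ccc(OCc3ccccc3)c(OCc3ccccc3)c1)[C@@H](O)[C@H]2OCCOCC | intermediate
9 | 8-bromo-octa-O-benzyl procyanidin B3: [8-bromo-tetra-O-benzylcatechin]-(4α→8)-[tetra-O-benzylcatechin], both units 2,3-trans, interflavan bond 3,4-trans | c1ccccc1COc1cc(OCc2ccccc2)c2c(c1Br)O[C@H](c1ccc(OCc3ccccc3)c(OCc3ccccc3)c1)[C@@H](O)[C@@H]2c1c(OCc3ccccc3)cc(OCc3ccccc3)c2c1O[C@H](c1ccc(OCc3ccccc3)c(OCc3ccccc3)c1)[C@@H](O)C2 | intermediate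
10 | compound 9 with a 4β-hydroxyl on the lower unit (lower unit (2R,3S,4S)-flavan-3,4-cis-diol) | c1ccccc1COc1cc(OCc2ccccc2)c2c(c1Br)O[C@H](c1ccc(OCc3ccccc3)c(OCc3ccccc3)c1)[C@@H](O)[C@@H]2c1c(OCc3ccccc3)cc(OCc3ccccc3)c2c1O[C@H](c1ccc(OCc3ccccc3)c(OCc3ccccc3)c1)[C@@H](O)[C@H]2O | intermediate
11 | cyclic pentafluorophenylboronate of 10 (2-pentafluorophenyl-1,3,2-dioxaborolane cis-fused across O3/O4 of the lower unit) | c1ccccc1COc1cc(OCc2ccccc2)c2c(c1Br)O[C@H](c1ccc(OCc3ccccc3)c(OCc3ccccc3)c1)[C@@H](O)[C@@H]2c1c(OCc3ccccc3)cc(OCc3ccccc3)c2c1O[C@H](c1ccc(OCc3ccccc3)c(OCc3ccccc3)c1)[C@@H](OB(c5c(F)c(F)c(F)c(F)c5F)O4)[C@H]24 | intermediate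
12 | bromo-capped hexadeca-O-benzyl tetramer: [8-bromo-tetra-O-benzylcatechin]-(4α→8)-[tetra-O-benzylcatechin]-(4α→8)-[tetra-O-benzylcatechin]-(4α→8)-[tetra-O-benzylepicatechin], four free 3-OH | c1ccccc1COc1cc(OCc2ccccc2)c2c(c1Br)O[C@H](c1ccc(OCc3ccccc3)c(OCc3ccccc3)c1)[C@@H](O)[C@@H]2c1c(OCc3ccccc3)cc(OCc3ccccc3)c2c1O[C@H](c1ccc(OCc3ccccc3)c(OCc3ccccc3)c1)[C@@H](O)[C@@H]2c1c(OCc3ccccc3)cc(OCc3ccccc3)c2c1O[C@H](c1ccc(OCc3ccccc3)c(OCc3ccccc3)c1)[C@@H](O)[C@@H]2c1c(OCc3ccccc3)cc(OCc3ccccc3)c2c1O[C@H](c1ccc(OCc3ccccc3)c(OCc3ccccc3)c1)[C@H](O)C2 | intermediate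
13 | catechin-(4α→8)-catechin-(4α→8)-catechin-(4α→8)-epicatechin (CNP0236700.7) | Oc1cc(O)c2c(c1)O[C@H](c1ccc(O)c(O)c1)[C@@H](O)[C@@H]2c1c(O)cc(O)c2c1O[C@H](c1ccc(O)c(O)c1)[C@@H](O)[C@@H]2c1c(O)cc(O)c2c1O[C@H](c1ccc(O)c(O)c1)[C@@H](O)[C@@H]2c1c(O)cc(O)c2c1O[C@H](c1ccc(O)c(O)c1)[C@H](O)C2 | target

**Step count**
Total steps: 10. Longest linear sequence: 7 (steps 1, 5, 6, 7, 8, 9, 10).

**Three steps most likely to fail**

Step 9 (the proposed new union). The risk is that the boronate does not ionise cleanly or that the fluoro alcohol medium causes scrambling. The fallback uses known chemistry and sets out from 9. DDQ and 2-ethoxyethanol in CH2Cl2 convert 9 into the bromo-capped dimer with a 4β-(2-ethoxyethoxy) group on its lower unit F1. This is condensed 1:1 with 6 under Yb(OTf)3 in CH2Cl2 at rt (or Me3SiOTf at −78 °C). That is the established ether leaving group/Lewis acid Friedel–Crafts approach, and it comes back to the route at 12.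

Step 8 (site-selective DDQ/water oxidation of the dimer). The risk is over-oxidation to the 4-ketone or attack at the wrong benzylic position. The fallback drops dimer oxidation and grows the chain linearly from 6 with monomer electrophiles. Compound 6 (3 equiv) and 5 with Me3SiOTf in CH2Cl2 at −78 °C give the dodeca-O-benzyl catechin-(4α→8)-catechin-(4α→8)-epicatechin trimer F2. F2 is then coupled at its top C8 with the bromo-capped monomer electrophile 8 under the same conditions, and the route is rejoined at 12.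

Step 10 (global hydrogenolysis with simultaneous debromination). The risk is incomplete C–Br cleavage, or HBr-induced interflavan scission and base-induced epimerisation. The fallback separates the two events and sets out from 12. Bromine–lithium exchange with n-BuLi (6 equiv, THF, −78 °C) and a MeOH quench give the bromine-free hexadeca-O-benzyl tetramer F3. F3 is then hydrogenolysed under neutral conditions (H2, Pd(OH)2/C, THF/MeOH/H2O) and the route is rejoined at 13.

**Further compounds**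
F1 | step 9 | [8-bromo-tetra-O-benzylcatechin]-(4α→8)-[(2R,3S,4S)-tetra-O-benzyl-4-(2-ethoxyethoxy)flavan-3-ol] | c1ccccc1COc1cc(OCc2ccccc2)c2c(c1Br)O[C@H](c1ccc(OCc3ccccc3)c(OCc3ccccc3)c1)[C@@H](O)[C@@H]2c1c(OCc3ccccc3)cc(OCc3ccccc3)c2c1O[C@H](c1ccc(OCc3ccccc3)c(OCc3ccccc3)c1)[C@@H](O)[C@H]2OCCOCC
F2 | step 8 | dodeca-O-benzyl catechin-(4α→8)-catechin-(4α→8)-epicatechin trimer | c1ccccc1COc1cc(OCc2ccccc2)c2c(c1)O[C@H](c1ccc(OCc3ccccc3)c(OCc3ccccc3)c1)[C@@H](O)[C@@H]2c1c(OCc3ccccc3)cc(OCc3ccccc3)c2c1O[C@H](c1ccc(OCc3ccccc3)c(OCc3ccccc3)c1)[C@@H](O)[C@@H]2c1c(OCc3ccccc3)cc(OCc3ccccc3)c2c1O[C@H](c1ccc(OCc3ccccc3)c(OCc3ccccc3)c1)[C@H](O)C2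
F3 | step 10 | hexadeca-O-benzyl catechin-(4α→8)-catechin-(4α→8)-catechin-(4α→8)-epicatechin (no bromine) | c1ccccc1COc1cc(OCc2ccccc2)c2c(c1)O[C@H](c1ccc(OCc3ccccc3)c(OCc3ccccc3)c1)[C@@H](O)[C@@H]2c1c(OCc3ccccc3)cc(OCc3ccccc3)c2c1O[C@H](c1ccc(OCc3ccccc3)c(OCc3ccccc3)c1)[C@@H](O)[C@@H]2c1c(OCc3ccccc3)cc(OCc3ccccc3)c2c1O[C@H](c1ccc(OCc3ccccc3)c(OCc3ccccc3)c1)[C@@H](O)[C@@H]2c1c(OCc3ccccc3)cc(OCc3ccccc3)c2c1O[C@H](c1ccc(OCc3ccccc3)c(OCc3ccccc3)c1)[C@H](O)C2
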